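The cyclohexene is opened at its only C=C bond, C5=C6, which lies between the quaternary carbinol C1 and the secondary carbinol C4. Ring-closing metathesis of an acyclic 1,7-diene forms that bond and the six-membered ring in one operation, with all four stereocentres and both benzoates already in place. The step exploits the cis C1/C2 diol: as an isopropylidene acetal it holds the C1 vinyl group and the C2–C4 chain cis on a dioxolane, pre-organising the closure. The diene comes from D-mannose (C1 and C2, by formaldehyde aldol of the lactol and methylenation) and a reagent-controlled syn-alkoxyallylboration (C3 and C4).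

Key step: step 7

Remark: the name is read as the (1S,2S,3R,4S) configuration drawn by the SMILES; C1–C6 below are the ring atoms of the target, C1 being the quaternary carbinol carbon. Allyl methoxymethyl ether is taken as a purchasable compound.

Step 1
Reactants: 1 2,3:5,6-di-O-isopropylidene-α-D-mannofuranose
Product: 2 2-C-(hydroxymethyl)-2,3:5,6-di-O-isopropylidene-D-mannofuranose (lactol, anomeric mixture)
Conditions: 37% aq. HCHO, K2CO3, MeOH, 65 °C
Reagents that add atoms: formaldehyde, C=O
Why: Base-mediated crossed aldol (hydroxymethylation) of the open aldehyde tautomer of the lactol, in which the C2 enolate held in the dioxolane takes up formaldehyde anti to the C4 substituent on C3; because the aldol is reversible and only the isomer with C1 and C4 cis on the dioxolane can re-close to the cis-fused furanose, the quaternary carbon should form with O2 in its original position and CH2OH in place of H2 (this sets C1 of the target).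

Step 2
Reactants: 2 2-C-(hydroxymethyl)-2,3:5,6-di-O-isopropylidene-D-mannofuranose
Product: 3 1,2-dideoxy-3-C-(hydroxymethyl)-3,4:6,7-di-O-isopropylidene-D-manno-hept-1-enitol
Conditions: Ph3PCH3Br, n-BuLi (excess ylide), THF, 0 °C to 40 °C
Reagents that add atoms: methyltriphenylphosphonium bromide, C[P+](c1ccccc1)(c1ccccc1)c1ccccc1.[Br-]
Why: Wittig methylenation of the lactol through its aldehyde tautomer turns the anomeric carbon into the vinyl group on the quaternary carbon without touching a stereocentre, lithium alkoxides and a cold start being chosen to keep retro-aldol loss of formaldehyde slow.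

Step 3
Reactants: 3 1,2-dideoxy-3-C-(hydroxymethyl)-3,4:6,7-di-O-isopropylidene-D-manno-hept-1-enitol
Product: 4 3-C-(benzoyloxymethyl)-1,2-dideoxy-3,4:6,7-di-O-isopropylidene-D-manno-hept-1-enitol
Conditions: BzCl (1.05 equiv), pyridine, CH2Cl2, −30 °C to 0 °C
Reagents that add atoms: benzoyl chloride, O=C(Cl)c1ccccc1
Why: Kinetically selective O-acylation, the primary hydroxyl reacting ahead of the secondary C5 hydroxyl that is flanked by two dioxolane-bearing carbons, while the 1,4-diol spacing should make later benzoyl migration slow.

Step 4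
Reactants: 4 3-C-(benzoyloxymethyl)-1,2-dideoxy-3,4:6,7-di-O-isopropylidene-D-manno-hept-1-enitol
Product: 6 [(4S,5R)-4-ethenyl-5-formyl-2,2-dimethyl-1,3-dioxolan-4-yl]methyl benzoate, via triol 5 (not isolated)
Conditions: H5IO6 (2.5 equiv), EtOAc, rt
Reagents that add atoms: none
Why: Periodic acid should first hydrolyse the terminal, less hindered isopropylidene acetal and then cleave the liberated 5,6,7-triol twice (Malaprade glycol cleavage), so that C5 becomes the aldehyde while C6 and C7 leave as formic acid and formaldehyde; the acetal on the quaternary carbon hydrolyses more slowly and the α-stereocentre is not enolised under these acidic conditions.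

Step 5
Reactants: 6 [(4S,5R)-4-ethenyl-5-formyl-2,2-dimethyl-1,3-dioxolan-4-yl]methyl benzoate; 7 allyl methoxymethyl ether
Product: 9 [(4S,5S)-4-ethenyl-5-[(1R,2S)-1-hydroxy-2-(methoxymethoxy)but-3-en-1-yl]-2,2-dimethyl-1,3-dioxolan-4-yl]methyl benzoate, via borinate 8 (not isolated)
Conditions: 7, s-BuLi, THF, −78 °C; (+)-Ipc2BOMe (from (−)-α-pinene); BF3·OEt2; then 6, −78 °C; H2O2, pH 7 phosphate buffer, 0 °C to rt
Reagents that add atoms: none
Why: Brown-type asymmetric alkoxyallylboration through a closed chair transition state, in which the Z geometry of the γ-(methoxymethoxy)allylborane gives the syn relation between the new hydroxyl carbon (C3 of the target) and the OMOM carbon (C4 of the target) and the isopinocampheyl groups direct attack to the Re face of the aldehyde, reagent control being relied on to override the intrinsic anti preference of the α-alkoxy aldehyde; the ester should be spared because no free organolithium remains after borate formation.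

Step 6
Reactants: 9 [(4S,5S)-4-ethenyl-5-[(1R,2S)-1-hydroxy-2-(methoxymethoxy)but-3-en-1-yl]-2,2-dimethyl-1,3-dioxolan-4-yl]methyl benzoate
Product: 10 [(4S,5S)-5-[(1R,2S)-1-(benzoyloxy)-2-(methoxymethoxy)but-3-en-1-yl]-4-ethenyl-2,2-dimethyl-1,3-dioxolan-4-yl]methyl benzoate
Conditions: BzCl, pyridine, DMAP (cat.), CH2Cl2, 0 °C to rt
Reagents that add atoms: benzoyl chloride, O=C(Cl)c1ccccc1
Why: DMAP-catalysed acylation of the only free hydroxyl should install the C3 benzoate with retention of configuration.

Step 7
Reactants: 10 [(4S,5S)-5-[(1R,2S)-1-(benzoyloxy)-2-(methoxymethoxy)but-3-en-1-yl]-4-ethenyl-2,2-dimethyl-1,3-dioxolan-4-yl]methyl benzoate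
Product: 11 [(3aS,4R,5S,7aS)-4-(benzoyloxy)-5-(methoxymethoxy)-2,2-dimethyl-3a,4,5,7a-tetrahydro-1,3-benzodioxol-7a-yl]methyl benzoate
Conditions: second-generation Grubbs catalyst RuCl2(=CHPh)(H2IMes)(PCy3) (5 mol%), CH2Cl2 (5 mM), 40 °C
Reagents that add atoms: none
Why: Ring-closing olefin metathesis, in which the ruthenium alkylidene should load on the less hindered vinyl group next to the OMOM carbon, add across the vinyl group on the quaternary dioxolane carbon by [2+2] cycloaddition and release the ring by cycloreversion, loss of ethylene making the step irreversible. The closest known reaction type is RCM of sugar-derived 1,7-dienes to polyoxygenated cyclohexenes, including cases with a fully substituted allylic carbinol carbon. The six-membered carbocycle closes by this 1,7-diene metathesis as a ring cis-fused to the dioxolane, and the new C5=C6 bond can only be Z in a ring of this size. No new stereocentre is formed, and the four existing ones sit away from any acidic or basic site and should pass unchanged. The selectivity needed is cyclisation over cross-metathesis oligomerisation and over alkene isomerisation, and it is secured by the cis arrangement of the two alkenyl arms on the dioxolane (C1 vinyl and C2 chain), by the absence of free allylic hydroxyls and by high dilution.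

Step 8
Reactants: 11 [(3aS,4R,5S,7aS)-4-(benzoyloxy)-5-(methoxymethoxy)-2,2-dimethyl-3a,4,5,7a-tetrahydro-1,3-benzodioxol-7a-yl]methyl benzoate
Product: 12 1α-benzoyloxymethyl-3α-benzoyloxycyclohex-5-en-1β,2β,4β-triol
Conditions: Me2BBr (4 equiv), CH2Cl2, −78 °C; then aq. NaHCO3, 0 °C
Reagents that add atoms: none
Why: Me2BBr cleaves acetal-type C–O bonds (the MOM ether and the isopropylidene acetal) through bromo-ether intermediates at low temperature without attacking benzoate esters or the alkene, and the cold, non-basic conditions should prevent 1,2-benzoyl migration, so all stereocentres are retained.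

Compound list
1 | 2,3:5,6-di-O-isopropylidene-α-D-mannofuranose | O[C@H]1O[C@H]([C@H]2COC(C)(C)O2)[C@@H]3OC(C)(C)O[C@H]13 | starting material
2 | 2-C-(hydroxymethyl)-2,3:5,6-di-O-isopropylidene-D-mannofuranose (anomeric mixture) | OC1O[C@H]([C@H]2COC(C)(C)O2)[C@@H]3OC(C)(C)O[C@]13CO | intermediate
3 | 1,2-dideoxy-3-C-(hydroxymethyl)-3,4:6,7-di-O-isopropylidene-D-manno-hept-1-enitol | C=C[C@@]1(CO)OC(C)(C)O[C@H]1[C@H](O)[C@H]2COC(C)(C)O2 | intermediate
4 | 3-C-(benzoyloxymethyl)-1,2-dideoxy-3,4:6,7-di-O-isopropylidene-D-manno-hept-1-enitol | C=C[C@@]1(COC(=O)c2ccccc2)OC(C)(C)O[C@H]1[C@H](O)[C@H]3COC(C)(C)O3 | intermediate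
5 | 3-C-(benzoyloxymethyl)-1,2-dideoxy-3,4-O-isopropylidene-D-manno-hept-1-enitol (5,6,7-triol, not isolated) | C=C[C@@]1(COC(=O)c2ccccc2)OC(C)(C)O[C@H]1[C@H](O)[C@H](O)CO | intermediate
6 | [(4S,5R)-4-ethenyl-5-formyl-2,2-dimethyl-1,3-dioxolan-4-yl]methyl benzoate | C=C[C@@]1(COC(=O)c2ccccc2)OC(C)(C)O[C@H]1C=O | intermediate
7 | allyl methoxymethyl ether, 3-(methoxymethoxy)prop-1-ene | C=CCOCOC | starting material
8 | O-diisopinocampheylboryl derivative (borinate ester) of 9, not isolated | C=C[C@@]1(COC(=O)c2ccccc2)OC(C)(C)O[C@H]1[C@H](OB([C@H]3C[C@H]4C[C@@H]([C@@H]3C)C4(C)C)[C@H]3C[C@H]4C[C@@H]([C@@H]3C)C4(C)C)[C@@H](OCOC)C=C | intermediate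
9 | [(4S,5S)-4-ethenyl-5-[(1R,2S)-1-hydroxy-2-(methoxymethoxy)but-3-en-1-yl]-2,2-dimethyl-1,3-dioxolan-4-yl]methyl benzoate | C=C[C@@]1(COC(=O)c2ccccc2)OC(C)(C)O[C@H]1[C@H](O)[C@@H](OCOC)C=C | intermediate
10 | [(4S,5S)-5-[(1R,2S)-1-(benzoyloxy)-2-(methoxymethoxy)but-3-en-1-yl]-4-ethenyl-2,2-dimethyl-1,3-dioxolan-4-yl]methyl benzoate | C=C[C@@]1(COC(=O)c2ccccc2)OC(C)(C)O[C@H]1[C@H](OC(=O)c2ccccc2)[C@@H](OCOC)C=C | intermediate
11 | [(3aS,4R,5S,7aS)-4-(benzoyloxy)-5-(methoxymethoxy)-2,2-dimethyl-3a,4,5,7a-tetrahydro-1,3-benzodioxol-7a-yl]methyl benzoate (1,2-O-isopropylidene-4-O-methoxymethyl derivative of the target) | O=C(OC[C@@]1(O2)C=C[C@H](OCOC)[C@@H](OC(=O)c3ccccc3)[C@@H]1OC2(C)C)c1ccccc1 | intermediate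
12 | 1α-benzoyloxymethyl-3α-benzoyloxycyclohex-5-en-1β,2β,4β-triol, (1S,2S,3R,4S) | O=C(OC[C@@]1(O)C=C[C@H](O)[C@@H](OC(=O)c2ccccc2)[C@@H]1O)c1ccccc1 | target

Total step count: 8. Longest linear sequence: 8 steps (from 1).

Steps most likely to fail

Step 5. The reagent has to act against the intrinsic facial preference of a hindered α-alkoxy aldehyde, so poor facial selectivity or sluggish addition is possible. The fallback replaces reagent control by substrate chelation control. It sets out from 6 and 7: 7 is lithiated (s-BuLi, THF, −78 °C) and quenched with Bu3SnCl to give (Z)-tributyl[3-(methoxymethoxy)prop-2-en-1-yl]stannane F1, which is added to 6 with MgBr2·OEt2 in CH2Cl2 at −20 °C. Chelation of magnesium between the aldehyde oxygen and the dioxolane oxygen on the α-carbon should direct attack syn to that oxygen, and the open transition state of the (Z)-alkoxyallylstannane should give the syn C3/C4 pair, both relations being those required. The fallback comes back to the route at 9.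

Step 2. The open hydroxy-aldehyde is a β-alkoxide aldehyde with a quaternary α-carbon, so retro-aldol loss of formaldehyde may compete with olefination, and lactol opening may be slow. The fallback is a Peterson olefination in two operations. It sets out from 2: addition of Me3SiCH2MgCl (excess, THF, 0 °C to rt), whose magnesium alkoxides should not fragment, gives 1-deoxy-3-C-(hydroxymethyl)-3,4:6,7-di-O-isopropylidene-1-(trimethylsilyl)-D-manno-heptitol F2 as a mixture of C2 epimers. Both epimers should converge on the same terminal alkene by syn elimination with KH in THF. The fallback comes back to the route at 3.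

Step 7. The vinyl group on the fully substituted dioxolane carbon may engage slowly, so the loaded alkylidene could dimerise through the unhindered alkene instead of cyclising. The fallback moves the deprotection ahead of the ring closure. It sets out from 10: Me2BBr (CH2Cl2, −78 °C, then aq. NaHCO3) gives (3S,4S,5R,6S)-5-(benzoyloxy)-3,4,6-trihydroxy-3-ethenylhept-6-en-3-ylmethyl benzoate, the free triol diene F3, and ring-closing metathesis of F3 with the second-generation Hoveyda–Grubbs catalyst RuCl2(=CH-2-(i-PrO)C6H4)(H2IMes) in CH2Cl2 at 40 °C should profit from the less encumbered tertiary carbinol and from acceleration by free allylic hydroxyls. The fallback comes back to the route at 12.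

Further compounds
F1 | step 5 | (Z)-tributyl[3-(methoxymethoxy)prop-2-en-1-yl]stannane | CCCC[Sn](CCCC)(CCCC)C/C=C\OCOC
F2 | step 2 | 1-deoxy-3-C-(hydroxymethyl)-3,4:6,7-di-O-isopropylidene-1-(trimethylsilyl)-D-manno-heptitol (C2 epimers) | C[Si](C)(C)CC(O)[C@@]1(CO)OC(C)(C)O[C@H]1[C@H](O)[C@H]2COC(C)(C)O2
F3 | step 7 | free triol diene, 1α-benzoyloxymethyl-3α-benzoyloxy seco-precursor of 12 with two terminal vinyl groups | C=C[C@](O)(COC(=O)c1ccccc1)[C@@H](O)[C@H](OC(=O)c1ccccc1)[C@@H](O)C=C
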